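**Strategy.** Ring B is cut across C4a'–C4' and C8a'–C1', giving (S)-cryptone and a 2-silyloxybutadiene. One Diels–Alder reaction closes ring B, puts oxygen on the future spiro carbon C2' and, by cis addition anti to the C8' isopropyl group, sets the ring-fusion centre C4a' of ring A with its C4' bond trans to isopropyl and (after convex-face hydrogenation) cis to the C5' methyl, a pattern that equilibration would not give. The dienophile carries the single purchased stereocentre; the diene is used as its tert-butyldimethylsilyl ether so that the adduct's enol silane survives and masks C2'. Enone formation, methylenation and a benzaldehyde/diformylphloroglucinol hetero-Diels–Alder reaction then build the spiro-chroman.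

Key step: step 2

Remark (assumption): (S)-cryptone, 2,4,6-trihydroxybenzene-1,3-dicarbaldehyde and Cp2TiMe2 are taken as purchasable; the enone is otherwise two steps from isovaleraldehyde and but-3-en-2-one by an amine-catalysed Michael addition/aldol condensation.

Locants: decalin C1'–C8a' (C2' spiro, C5' methyl, C8' isopropyl; ring A = C4a', C5'–C8', C8a'; ring B = C1'–C4', C4a', C8a'); chroman O1, C2 (= C2'), C3, C4 (phenyl-bearing).

Step 1
Reactants: 1 but-3-en-2-one (methyl vinyl ketone)
Product: 2 2-[(tert-butyldimethylsilyl)oxy]buta-1,3-diene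
Conditions: TBSOTf, Et3N, Et2O, 0 °C to rt
Reagents that add atoms: tert-butyldimethylsilyl trifluoromethanesulfonate (TBSOTf), CC(C)(C)[Si](C)(C)OS(=O)(=O)C(F)(F)F
Why: Silyl enol ether formation by soft enolisation of the methyl ketone (the vinyl side has no enolisable hydrogen) should give the cross-conjugated 2-silyloxy diene; no stereocentre is formed.

Step 2
Reactants: 3 (S)-cryptone, (4S)-4-(propan-2-yl)cyclohex-2-en-1-one; 2 2-[(tert-butyldimethylsilyl)oxy]buta-1,3-diene
Product: 4 cis-fused keto enol silane (4S,4aS,8aS)-6-[(tert-butyldimethylsilyl)oxy]-4-(propan-2-yl)-3,4,4a,5,8,8a-hexahydronaphthalen-1(2H)-one (C5' ketone, C2'=C3' enol silane, H4a' and H8a' both on the isopropyl face)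
Conditions: 2 (excess), Tf2NH (5 mol %), CH2Cl2, −78 °C; Et3N quench
Reagents that add atoms: none
Why: The silyl triflimide formed in the flask from Tf2NH and a little diene activates the enone carbonyl of 3, and the nucleophilic CH2 terminus of the diene bonds to the β-carbon C8a' while the vinyl terminus bonds to C4a', either in one asynchronous [4+2] event or as a Mukaiyama–Michael/Michael sequence that ends in the same enol silane. The closest known reaction type is the acid-catalysed Diels–Alder reaction of 4-alkylcyclohex-2-enones with 2-silyloxybutadienes. Ring B is closed by suprafacial [4+2] addition across C4a'=C8a' (in the stepwise reading by a 6-endo-trig Michael closure of the ring A enol silane onto the tethered vinyl ketone), which can only give the cis ring fusion. Both new stereocentres are controlled by the resident C8' centre: the diene should approach the enone face anti to the pseudo-equatorial isopropyl group, and suprafacial delivery then fixes C4a' with its C4a'–C4' bond trans to isopropyl. The step needs anti facial selectivity, the para regiochemistry (siloxy carbon C2' 1,4 to C4a') and survival of the kinetic cis fusion and of the enol silane; these should be secured by the single stereocentre of 3, the donor oxygen at the diene 2-position, and the low temperature, amine quench and robust silyl group.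

Step 3
Reactants: 4 cis-fused keto enol silane
Product: 6 (4aS,8S,8aS)-5-methylidene-8-(propan-2-yl)octahydronaphthalen-2(1H)-one, via methylidene enol silane 5 (not isolated)
Conditions: Cp2TiMe2, toluene/THF, 70 °C, dark; then TBAF, AcOH, THF, 0 °C
Reagents that add atoms: dimethyltitanocene Cp2TiMe2, C[Ti](C)(C1C=CC=C1)C1C=CC=C1
Why: Petasis methylenation (non-basic titanium carbene) should convert the only carbonyl group, C5'=O, into the exocyclic alkene without epimerising the adjacent C4a' centre or touching the enol silane, which buffered fluoride then unmasks as the C2' ketone (desilylation); no new stereocentre is formed.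

Step 4
Reactants: 6 (4aS,8S,8aS)-5-methylidene-8-(propan-2-yl)octahydronaphthalen-2(1H)-one
Product: 7 (4aR,5R,8S,8aS)-5-methyl-8-(propan-2-yl)octahydronaphthalen-2(1H)-one (cis-fused, C5' methyl cis to C4')
Conditions: H2 (1 atm), RhCl(PPh3)3 (cat.), benzene/EtOH, rt
Reagents that add atoms: none
Why: Homogeneous hydrogenation should saturate the 1,1-disubstituted alkene without double-bond migration, with hydrogen delivered to the convex face of the cis-decalin (opposite the axial C4a'–C4' bond and ring B), which places the new equatorial methyl group cis to C4' (C5' R).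

Step 5
Reactants: 7 (4aR,5R,8S,8aS)-5-methyl-8-(propan-2-yl)octahydronaphthalen-2(1H)-one
Product: 8 trimethyl{[(4aR,5R,8S,8aS)-5-methyl-8-(propan-2-yl)-3,4,4a,5,6,7,8,8a-octahydronaphthalen-2-yl]oxy}silane (C1'=C2' enol silane)
Conditions: TMSCl, NaI, Et3N, MeCN, rt
Reagents that add atoms: chlorotrimethylsilane, C[Si](C)(C)Cl
Why: Equilibrating silyl enol ether formation (iodotrimethylsilane made in the flask, amine base) should favour the enol silane toward the ring fusion, the usual preference of cis-fused 2-decalones, helped here by relief of the gauche contact between C1' and the isopropyl-bearing C8'; only regiochemistry is at issue.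

Step 6
Reactants: 8 C1'=C2' trimethylsilyl enol ether
Product: 9 (4aR,5R,8S)-5-methyl-8-(propan-2-yl)-4,4a,5,6,7,8-hexahydronaphthalen-2(3H)-one (C2' ketone, C1'=C8a' alkene)
Conditions: Pd(OAc)2 (1.1 equiv), MeCN, rt
Reagents that add atoms: none
Why: Saegusa–Ito oxidation: the palladium enolate at C1' has H8a' as its only β-hydrogen, so β-hydride elimination should give the C1'=C8a' enone under neutral conditions that do not epimerise the γ-centres C4a' and C8'.

Step 7
Reactants: 9 (4aR,5R,8S)-5-methyl-8-(propan-2-yl)-4,4a,5,6,7,8-hexahydronaphthalen-2(3H)-one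
Product: 10 (1S,4R,4aR)-4-methyl-7-methylidene-1-(propan-2-yl)-1,2,3,4,4a,5,6,7-octahydronaphthalene (diene CH2=C2'–C1'=C8a')
Conditions: Cp2TiMe2, toluene/THF, 65 °C, dark
Reagents that add atoms: dimethyltitanocene Cp2TiMe2, C[Ti](C)(C1C=CC=C1)C1C=CC=C1
Why: Petasis methylenation adds the titanium carbene 1,2 to the enone carbonyl, so the s-trans diene should form without the dienolate formation that a basic ylide could cause and that would scramble C4a' or C8'.

Step 8
Reactants: 10 (1S,4R,4aR)-4-methyl-7-methylidene-1-(propan-2-yl)-1,2,3,4,4a,5,6,7-octahydronaphthalene; 11 benzaldehyde; 12 2,4,6-trihydroxybenzene-1,3-dicarbaldehyde (2,4-diformylphloroglucinol)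
Product: 14 Guajadial D, via o-quinone methide 13 (not isolated)
Conditions: ethylenediammonium diacetate (cat.), MeCN, 70 °C
Reagents that add atoms: none
Why: Domino Knoevenagel/inverse-electron-demand hetero-Diels–Alder reaction, the established way to spiro-chromans from exocyclic-methylene terpenes: 13 should add to the terminal C=CH2 with oxygen on the tertiary allylic carbon C2', the C–O bond forming axially on the ring B face anti to H4a' (C2' S) and the bulky C1'=C8a' arm exo to the heterodiene so that phenyl ends cis to C3' (C4 S); the diene is fixed s-trans and cannot react as a 4π partner.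

**Compound list**

1 | but-3-en-2-one (methyl vinyl ketone) | CC(=O)C=C | starting material
2 | 2-[(tert-butyldimethylsilyl)oxy]buta-1,3-diene | C=CC(=C)O[Si](C)(C)C(C)(C)C | intermediate
3 | (S)-cryptone, (4S)-4-(propan-2-yl)cyclohex-2-en-1-one | CC(C)[C@@H]1CCC(=O)C=C1 | starting material
4 | (4S,4aS,8aS)-6-[(tert-butyldimethylsilyl)oxy]-4-(propan-2-yl)-3,4,4a,5,8,8a-hexahydronaphthalen-1(2H)-one; cis-fused, new C–C bonds anti to isopropyl | CC(C)[C@@H]1CCC(=O)[C@H]2CC=C(O[Si](C)(C)C(C)(C)C)C[C@@H]12 | intermediate
5 | tert-butyl(dimethyl){[(4aS,8S,8aS)-5-methylidene-8-(propan-2-yl)-1,4,4a,5,6,7,8,8a-octahydronaphthalen-2-yl]oxy}silane (not isolated) | CC(C)[C@@H]1CCC(=C)[C@H]2CC=C(O[Si](C)(C)C(C)(C)C)C[C@@H]12 | intermediate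
6 | (4aS,8S,8aS)-5-methylidene-8-(propan-2-yl)octahydronaphthalen-2(1H)-one | CC(C)[C@@H]1CCC(=C)[C@H]2CCC(=O)C[C@@H]12 | intermediate
7 | (4aR,5R,8S,8aS)-5-methyl-8-(propan-2-yl)octahydronaphthalen-2(1H)-one (the C4a label changes by priority only; geometry as in 6) | CC(C)[C@@H]1CC[C@@H](C)[C@H]2CCC(=O)C[C@@H]12 | intermediate
8 | trimethyl{[(4aR,5R,8S,8aS)-5-methyl-8-(propan-2-yl)-3,4,4a,5,6,7,8,8a-octahydronaphthalen-2-yl]oxy}silane | CC(C)[C@@H]1CC[C@@H](C)[C@H]2CCC(O[Si](C)(C)C)=C[C@@H]12 | intermediate
9 | (4aR,5R,8S)-5-methyl-8-(propan-2-yl)-4,4a,5,6,7,8-hexahydronaphthalen-2(3H)-one | CC(C)[C@@H]1CC[C@@H](C)[C@H]2CCC(=O)C=C12 | intermediate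
10 | (1S,4R,4aR)-4-methyl-7-methylidene-1-(propan-2-yl)-1,2,3,4,4a,5,6,7-octahydronaphthalene | CC(C)[C@@H]1CC[C@@H](C)[C@H]2CCC(=C)C=C12 | intermediate
11 | benzaldehyde | O=Cc1ccccc1 | starting material
12 | 2,4,6-trihydroxybenzene-1,3-dicarbaldehyde | O=Cc1c(O)cc(O)c(C=O)c1O | starting material
13 | 5-benzylidene-2,4-dihydroxy-6-oxocyclohexa-1,3-diene-1,3-dicarbaldehyde (o-quinone methide, benzylidene geometry not fixed; not isolated) | O=C1C(=Cc2ccccc2)C(O)=C(C=O)C(O)=C1C=O | intermediate
14 | Guajadial D (C2' S, C4 S, C4a' R, C5' R, C8' S) | CC(C)[C@@H]1CC[C@@H](C)[C@H]2CC[C@@]3(C=C12)C[C@@H](c1ccccc1)c1c(O)c(C=O)c(O)c(C=O)c1O3 | target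

**Step count.** Total: 8 steps. Longest linear sequence: 8 steps (1 to 14 through the diene; 7 steps from 3).

**Steps most likely to fail**

Step 5. Enolisation may run toward C3' instead of C1', so that step 6 would deliver the C3'=C4' enone. The fallback is regiospecific; it sets out from 5 and returns at 9. Compound 5 is isolated after the methylenation and hydrogenated (H2, RhCl(PPh3)3) to the C5'-methyl enol silane F1. Saegusa–Ito oxidation of this regiodefined enol silane (Pd(OAc)2, O2, DMSO) gives the C3'=C4' enone F2, in which C1' is the only enolisable α-position. Kinetic deprotonation (LiN(iPr)2, THF, −78 °C) and sulfenylation with PhSO2SPh give the 1'-phenylsulfanyl enone F3. Conjugate reduction with [(Ph3P)CuH]6 gives the 1'-phenylsulfanyl ketone F4. Oxidation with mCPBA (−78 °C) gives the sulfoxide F5, whose thermal syn-elimination (toluene, 100 °C, CaCO3) can only involve H8a' and so gives 9.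

Step 8. The acid-sensitive diene may isomerise before it is trapped, and the cycloaddition may show poor facial or endo/exo selectivity, spreading material over C2'/C4 epimers. The fallback sets out from 11 and 12 and returns at 14. Compounds 11 and 12 are first condensed with morpholine (EtOH, rt; Mannich/Betti reaction) to the Mannich base F6, which is isolated. Heating F6 with 10 in toluene (80 °C) releases 13 slowly by loss of morpholine without free acid. The hetero-Diels–Alder step then runs apart from the condensation, in a neutral medium and at a low stationary concentration of 13.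

Step 2. Protodesilylation of the diene or the adduct, or arrest at the Michael stage, would erase the difference between the C2' and C5' carbonyl groups. The fallback sets out from 3 and 2 and returns at 6. The cycloaddition is run with stoichiometric Me2AlCl (CH2Cl2, −78 °C) and worked up with cold dilute HCl to give deliberately the cis-fused diketone F7. The unhindered C2' carbonyl is ketalised selectively (1,2-bis(trimethylsilyloxy)ethane, cat. TMSOTf, CH2Cl2, −78 °C) to the C2' dioxolane F8. Cp2TiMe2 methylenates C5' to the methylidene dioxolane F9, and pyridinium p-toluenesulfonate in wet acetone releases 6.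

**Further compounds**

F1 | step 5 | C2'=C3' tert-butyldimethylsilyl enol ether with C5' methyl (ring configuration as in 7) | CC(C)[C@@H]1CC[C@@H](C)[C@H]2CC=C(O[Si](C)(C)C(C)(C)C)C[C@@H]12
F2 | step 5 | cis-fused C2' ketone with C3'=C4' alkene | CC(C)[C@@H]1CC[C@@H](C)[C@H]2C=CC(=O)C[C@@H]12
F3 | step 5 | 1'-phenylsulfanyl C3'=C4' enone (C1' epimers) | CC(C)[C@@H]1CC[C@@H](C)[C@H]2C=CC(=O)C(Sc3ccccc3)[C@@H]12
F4 | step 5 | 1'-phenylsulfanyl C2' ketone (C1' epimers) | CC(C)[C@@H]1CC[C@@H](C)[C@H]2CCC(=O)C(Sc3ccccc3)[C@@H]12
F5 | step 5 | 1'-phenylsulfinyl C2' ketone (C1' and sulfur epimers) | CC(C)[C@@H]1CC[C@@H](C)[C@H]2CCC(=O)C(S(=O)c3ccccc3)[C@@H]12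
F6 | step 8 | 2,4,6-trihydroxy-5-[morpholin-4-yl(phenyl)methyl]benzene-1,3-dicarbaldehyde (racemic) | O=Cc1c(O)c(C=O)c(O)c(C(c2ccccc2)N2CCOCC2)c1O
F7 | step 2 | cis-fused (4a'S,8'S,8a'S) C2',C5'-diketone | CC(C)[C@@H]1CCC(=O)[C@H]2CCC(=O)C[C@@H]12
F8 | step 2 | C2' ethylene ketal of the C5' ketone | CC(C)[C@@H]1CCC(=O)[C@H]2CCC3(OCCO3)C[C@@H]12
F9 | step 2 | C2' ethylene ketal with C5' methylidene | CC(C)[C@@H]1CCC(=C)[C@H]2CCC3(OCCO3)C[C@@H]12
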